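**Retrosynthetic overview**

- The target is traced back, through desilylation and two Wittig homologations of an exo C7 aldehyde, to a 7-methylene bicyclo[3.3.1]nonane-2,4,9-trione (C1 = bridgehead beside C8Me2, C5 = bridgehead beside C6H2, C9 = bridging C=O).
- Key disconnection C5–C6 (ring B: C1–C8–C7–C6–C5–C9). C6 and the exocyclic carbon on C7 are the two CH2 termini of a 2-substituted allyl unit whose central carbon C7 hangs on C8Me2. A π-allylpalladium made from the primary allylic carbonate is captured by the C5 enol carbon of a dearomatised acylphloroglucinol, and both termini give the same six-membered ring.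
- C1–C8 (two adjoining quaternary carbons) is not made by π-allyl capture, which would take the primary terminus. It is made by an aromatic Claisen shift from a ring oxygen, which inverts a 2-substituted prenyl ether and dearomatises the ring; C1 is resolved at that stage.
- The arene is bis-C-geranylated maclurin (Houben–Hoesch from phloroglucinol and 3,4-dihydroxybenzonitrile) with the catechol as silyl ethers; the allyl unit comes from diethyl isopropylidenemalonate.
- Ring order: ring A (C1–C2–C3–C4–C5–C9) is the phloroglucinol nucleus; ring B closes in the key step.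

Key step: step 9

Remark: monocyclic precursors are numbered like the bicyclic core, enolised triones are drawn as one tautomer, and it is assumed that the enantiomers of the racemic Claisen product can be separated on a chiral stationary phase.

**Step 1**
Reactants: 1 phloroglucinol; 2 3,4-dihydroxybenzonitrile
Product: 4 maclurin, via ketiminium chloride 3 (not isolated)
Conditions: ZnCl2, HCl (g), Et2O, 0 °C; then H2O, reflux
Reagents that add atoms: water, O
Why: Houben–Hoesch acylation: the HCl/ZnCl2-activated nitrile attacks the electron-rich ring once, the ketiminium salt is deactivated against a second acylation, and water hydrolyses it to the ketone.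

**Step 2**
Reactants: 4 maclurin; 5 geranyl bromide
Product: 6 3,5-di-C-geranylmaclurin
Conditions: 5 (2.1 equiv), KOH, Na2B4O7, H2O, N2, 0 °C → rt
Reagents that add atoms: none
Why: C-alkylation of the phloroglucinolate (SN2) in water, where hydrogen bonding to the phenoxide oxygens steers geranyl bromide to the two free ring carbons, while borate holds the catechol as a cyclic ester so that it is neither O-alkylated nor air-oxidised.

**Step 3**
Reactants: 6 3,5-di-C-geranylmaclurin
Product: 7 catechol bis(triisopropylsilyl) ether of 6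
Conditions: iPr3SiCl (2.3 equiv), imidazole, DMF, 0 °C → rt
Reagents that add atoms: triisopropylsilyl chloride, CC(C)[Si](Cl)(C(C)C)C(C)C
Why: Imidazole-promoted silylation takes the two unhindered catechol hydroxyls, because the phloroglucinol hydroxyls are either chelated to the ketone or flanked by two geranyl groups.

**Step 4**
Reactants: 8 diethyl isopropylidenemalonate
Product: 9 2-(propan-2-ylidene)propane-1,3-diol
Conditions: iBu2AlH, CH2Cl2, −78 → 0 °C; aq. sodium potassium tartrate
Reagents that add atoms: none
Why: 1,2-Reduction of both conjugated ester groups by iBu2AlH gives the symmetrical bis-allylic diol without touching the tetrasubstituted alkene.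

**Step 5**
Reactants: 9 2-(propan-2-ylidene)propane-1,3-diol
Product: 10 2-(hydroxymethyl)-3-methylbut-2-en-1-yl methyl carbonate
Conditions: ClCO2Me (substoichiometric), pyridine, CH2Cl2, −20 °C
Reagents that add atoms: methyl chloroformate, COC(=O)Cl
Why: Statistical mono-acylation of the symmetrical diol with a chloroformate, run with the diol in excess (recovered), installs the future palladium leaving group.

**Step 6**
Reactants: 7 bis-silyl arene; 10 allylic alcohol
Product: 11 aryl 2-(methoxycarbonyloxymethyl)-3-methylbut-2-enyl ether at the phenol oxygen between the geranyl groups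
Conditions: PPh3, DIAD, THF, 0 °C → rt
Reagents that add atoms: none
Why: Mitsunobu etherification (SN2 at the primary allylic carbon) engages the most acidic, non-chelated phenol between the geranyl groups, and an ether at either of the other oxygens would in any case converge on the same product in step 7.

**Step 7**
Reactants: 11 aryl allyl ether
Product: 12 racemic dearomatised acylphloroglucinol with the C1 arm CMe2–C(=CH2)–CH2OCO2Me
Conditions: PhMe, BHT, 100 °C, stopped at full conversion
Reagents that add atoms: none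
Why: Aromatic Claisen rearrangement: the concerted [3,3] shift inverts the allyl unit and bonds its CMe2 terminus to a geranylated ortho carbon (C1–C8), the dienone settles as the chelated enol-trione that cannot rearomatise, the lowest workable temperature is used so that a second [3,3] shift does not follow, and C1 is formed racemic.

**Step 8**
Reactants: 12 racemic precursor
Product: 13 (S)-enantiomer of 12
Conditions: preparative SFC, immobilised amylose tris(3,5-dimethylphenylcarbamate) phase, CO2/MeOH (0.1% HCO2H)
Reagents that add atoms: none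
Why: Resolution by preparative chromatography on a chiral stationary phase separates the antipodes of the configurationally stable quaternary C1; the (S)-enantiomer, to be identified by X-ray or ECD analysis, has the C1 configuration of the target.

**Step 9**
Reactants: 13 (S)-precursor
Product: 14 (1S,5S)-7-methylene bicyclo[3.3.1]nonane-2,4,9-trione (enol form, catechol silylated)
Conditions: Pd(PPh3)4 (5 mol %), THF, degassed, rt
Reagents that add atoms: none
Why: Pd(PPh3)4 as a zerovalent palladium source ionises the primary allylic methyl carbonate; loss of CO2 leaves methoxide, which deprotonates the vinylogous acid, and the C5 carbon of the enolate attacks a CH2 terminus of the cationic π-allyl complex (outer-sphere Tsuji–Trost alkylation). The closest known reaction type is the palladium-catalysed alkylation of cyclic 1,3-dicarbonyl compounds and of dearomatised acylphloroglucinols by 2-(acyloxymethyl)allyl units, which gives 7-methylene bicyclo[3.3.1]nonanes. Ring B (C1–C8–C7–C6–C5–C9) closes as a six-membered ring by attack on a terminus of the 2-substituted allyl whose central carbon C7 carries the tether; the two termini are constitutionally equivalent, so either attack gives the same ring with the other CH2 left as the exocyclic methylene. The new bridgehead stereocentre C5 is fixed by C1, because the three-carbon bridge can only span the ring cis from the already quaternary C1. The step needs C5-alkylation over O-alkylation (at O2 or O9) and over alkylation at C3: the cyclic allyl enol ethers from O-attack are ionised again by zerovalent palladium and drain to the C-alkylated bicycle, whereas C3 is the chelated, aroyl-bearing and least nucleophilic carbon, whose alkylation would cost the enolised β-triketone. Neutral conditions at room temperature should leave the geranyl chains, the aryl silyl ethers and the C1–geranyl bond untouched.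

**Step 10**
Reactants: 14 methylene bicycle
Product: 16 7-endo-hydroxymethyl bicycle, via B-alkyl-9-BBN adduct 15 (not isolated)
Conditions: 9-BBN (4 equiv), THF, 0 → 40 °C; then NaBO3·4H2O, H2O, rt
Reagents that add atoms: sodium perborate (NaBO3·4H2O), O[B-]1(O)OO[B-](O)(O)OO1.[Na+].[Na+]
Why: Hydroboration–oxidation: 9-BBN (in excess, since the acidic enol consumes one equivalent) adds to the 1,1-disubstituted methylene far faster than to the trisubstituted geranyl alkenes with boron on the terminal carbon, and hydrogen should reach C7 from the open exo face so that the CH2OH group is expected endo, which is corrected in step 11.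

**Step 11**
Reactants: 16 7-endo alcohol
Product: 18 7-exo aldehyde, via 7-endo aldehyde 17 (not isolated)
Conditions: Dess–Martin periodinane, CH2Cl2, 0 °C → rt; then DBU, rt
Reagents that add atoms: none
Why: Dess–Martin oxidation gives the aldehyde and DBU then equilibrates C7 through the enolate to the exo epimer, which is equatorial on chair ring B and avoids the clash with ring A, so the C7 configuration of the target is set under thermodynamic control.

**Step 12**
Reactants: 18 7-exo aldehyde
Product: 19 7-exo 2-methoxyvinyl bicycle (E/Z mixture)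
Conditions: Ph3P(CH2OMe)Cl, KN(SiMe3)2 (excess), THF, −78 → 0 °C
Reagents that add atoms: (methoxymethyl)triphenylphosphonium chloride, COC[P+](c1ccccc1)(c1ccccc1)c1ccccc1.[Cl-]
Why: Wittig methoxymethylenation of the aldehyde; the first equivalent of ylide turns the acyl-trione into its enolate, which shields C2, C4 and the aroyl carbonyl, and the C9 ketone between two quaternary carbons is too hindered to react.

**Step 13**
Reactants: 19 enol ether
Product: 20 7-exo 2-oxoethyl bicycle
Conditions: 1 M aq. HCl, THF, 0 °C → rt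
Reagents that add atoms: water, O
Why: Acid hydrolysis of the enol ether gives the one-carbon-homologated aldehyde, and dilute acid at low temperature is chosen to spare the aryl silyl ethers and the geranyl alkenes.

**Step 14**
Reactants: 20 homologated aldehyde
Product: 21 bis(triisopropylsilyl) ether of the target
Conditions: iPrPPh3I, KN(SiMe3)2 (excess), THF, −78 °C → rt
Reagents that add atoms: isopropyltriphenylphosphonium iodide, CC(C)[P+](c1ccccc1)(c1ccccc1)c1ccccc1.[I-]
Why: Wittig olefination with the isopropylidene ylide completes the prenyl group on C7, again with excess ylide to cover the acidic enol.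

**Step 15**
Reactants: 21 bis-silyl ether
Product: 22 target CNP0178719.1
Conditions: Bu4NF, AcOH, THF, 0 °C
Reagents that add atoms: none
Why: Fluoride cleaves the two aryl silyl ethers (desilylation) under acetic-acid-buffered conditions that avoid base- or acid-induced cyclisation of the enol onto the geranyl chains.

**Compound list**

1 | phloroglucinol | Oc1cc(O)cc(O)c1 | starting material
2 | 3,4-dihydroxybenzonitrile | N#Cc1ccc(O)c(O)c1 | starting material
3 | (3,4-dihydroxyphenyl)(2,4,6-trihydroxyphenyl)methaniminium chloride | [NH2+]=C(c1ccc(O)c(O)c1)c1c(O)cc(O)cc1O.[Cl-] | intermediate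
4 | maclurin, (3,4-dihydroxyphenyl)(2,4,6-trihydroxyphenyl)methanone | O=C(c1ccc(O)c(O)c1)c1c(O)cc(O)cc1O | intermediate
5 | geranyl bromide, (E) | CC(C)=CCC/C(C)=C/CBr | starting material
6 | (3,4-dihydroxyphenyl){3,5-bis[(2E)-3,7-dimethylocta-2,6-dienyl]-2,4,6-trihydroxyphenyl}methanone | O=C(c1ccc(O)c(O)c1)c1c(O)c(C/C=C(\C)CCC=C(C)C)c(O)c(C/C=C(\C)CCC=C(C)C)c1O | intermediate
7 | 3',4'-bis(triisopropylsilyl) ether of 6 | O=C(c1ccc(O[Si](C(C)C)(C(C)C)C(C)C)c(O[Si](C(C)C)(C(C)C)C(C)C)c1)c1c(O)c(C/C=C(\C)CCC=C(C)C)c(O)c(C/C=C(\C)CCC=C(C)C)c1O | intermediate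
8 | diethyl isopropylidenemalonate | CCOC(=O)C(=C(C)C)C(=O)OCC | starting material
9 | 2-(propan-2-ylidene)propane-1,3-diol | CC(C)=C(CO)CO | intermediate
10 | 2-(hydroxymethyl)-3-methylbut-2-en-1-yl methyl carbonate | CC(C)=C(CO)COC(=O)OC | intermediate
11 | 4-O-[2-(methoxycarbonyloxymethyl)-3-methylbut-2-enyl] ether of 7 (oxygen between the two geranyl groups) | O=C(c1ccc(O[Si](C(C)C)(C(C)C)C(C)C)c(O[Si](C(C)C)(C(C)C)C(C)C)c1)c1c(O)c(C/C=C(\C)CCC=C(C)C)c(OCC(=C(C)C)COC(=O)OC)c(C/C=C(\C)CCC=C(C)C)c1O | intermediate
12 | racemic 2-aroyl-3,5-dihydroxy-4,6-digeranyl-6-[3-(methoxycarbonyloxymethyl)-2-methylbut-3-en-2-yl]cyclohexa-2,4-dien-1-one, aroyl = 3,4-bis(triisopropylsilyloxy)benzoyl | O=C1C(C(=O)c2ccc(O[Si](C(C)C)(C(C)C)C(C)C)c(O[Si](C(C)C)(C(C)C)C(C)C)c2)=C(O)C(C/C=C(\C)CCC=C(C)C)=C(O)C1(C/C=C(\C)CCC=C(C)C)C(C)(C)C(=C)COC(=O)OC | intermediate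
13 | (S)-enantiomer of 12 (quaternary carbon = C1 of the bicycle) | O=C1C(C(=O)c2ccc(O[Si](C(C)C)(C(C)C)C(C)C)c(O[Si](C(C)C)(C(C)C)C(C)C)c2)=C(O)C(C/C=C(\C)CCC=C(C)C)=C(O)[C@]1(C/C=C(\C)CCC=C(C)C)C(C)(C)C(=C)COC(=O)OC | intermediate
14 | (1S,5S)-3-aroyl-1,5-digeranyl-4-hydroxy-8,8-dimethyl-7-methylidenebicyclo[3.3.1]non-3-ene-2,9-dione, aroyl as in 12 | CC(C)=CCC/C(C)=C/C[C@]12CC(=C)C(C)(C)[C@](C/C=C(\C)CCC=C(C)C)(C(=O)C(C(=O)c3ccc(O[Si](C(C)C)(C(C)C)C(C)C)c(O[Si](C(C)C)(C(C)C)C(C)C)c3)=C1O)C2=O | intermediate
15 | B-alkyl-9-BBN adduct of 14 (boron on the former methylene carbon, C7–H exo) | CC(C)=CCC/C(C)=C/C[C@]12C[C@H](CB4C5CCCC4CCC5)C(C)(C)[C@](C/C=C(\C)CCC=C(C)C)(C(=O)C(C(=O)c3ccc(O[Si](C(C)C)(C(C)C)C(C)C)c(O[Si](C(C)C)(C(C)C)C(C)C)c3)=C1O)C2=O | intermediate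
16 | (1S,5S)-7-endo-hydroxymethyl bicycle | CC(C)=CCC/C(C)=C/C[C@]12C[C@H](CO)C(C)(C)[C@](C/C=C(\C)CCC=C(C)C)(C(=O)C(C(=O)c3ccc(O[Si](C(C)C)(C(C)C)C(C)C)c(O[Si](C(C)C)(C(C)C)C(C)C)c3)=C1O)C2=O | intermediate
17 | (1S,5S)-7-endo-formyl bicycle | CC(C)=CCC/C(C)=C/C[C@]12C[C@H](C=O)C(C)(C)[C@](C/C=C(\C)CCC=C(C)C)(C(=O)C(C(=O)c3ccc(O[Si](C(C)C)(C(C)C)C(C)C)c(O[Si](C(C)C)(C(C)C)C(C)C)c3)=C1O)C2=O | intermediate
18 | (1S,5S)-7-exo-formyl bicycle | CC(C)=CCC/C(C)=C/C[C@]12C[C@@H](C=O)C(C)(C)[C@](C/C=C(\C)CCC=C(C)C)(C(=O)C(C(=O)c3ccc(O[Si](C(C)C)(C(C)C)C(C)C)c(O[Si](C(C)C)(C(C)C)C(C)C)c3)=C1O)C2=O | intermediate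
19 | (1S,5S)-7-exo-(2-methoxyvinyl) bicycle, E/Z mixture | CC(C)=CCC/C(C)=C/C[C@]12C[C@@H](C=COC)C(C)(C)[C@](C/C=C(\C)CCC=C(C)C)(C(=O)C(C(=O)c3ccc(O[Si](C(C)C)(C(C)C)C(C)C)c(O[Si](C(C)C)(C(C)C)C(C)C)c3)=C1O)C2=O | intermediate
20 | (1S,5S)-7-exo-(2-oxoethyl) bicycle | CC(C)=CCC/C(C)=C/C[C@]12C[C@@H](CC=O)C(C)(C)[C@](C/C=C(\C)CCC=C(C)C)(C(=O)C(C(=O)c3ccc(O[Si](C(C)C)(C(C)C)C(C)C)c(O[Si](C(C)C)(C(C)C)C(C)C)c3)=C1O)C2=O | intermediate
21 | 3',4'-bis(triisopropylsilyl) ether of the target (7-exo prenyl) | CC(C)=CCC/C(C)=C/C[C@]12C[C@@H](CC=C(C)C)C(C)(C)[C@](C/C=C(\C)CCC=C(C)C)(C(=O)C(C(=O)c3ccc(O[Si](C(C)C)(C(C)C)C(C)C)c(O[Si](C(C)C)(C(C)C)C(C)C)c3)=C1O)C2=O | intermediate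
22 | (1S,5S,7R)-3-(3,4-dihydroxybenzoyl)-1,5-bis[(2E)-3,7-dimethylocta-2,6-dienyl]-4-hydroxy-8,8-dimethyl-7-(3-methylbut-2-enyl)bicyclo[3.3.1]non-3-ene-2,9-dione (7-prenyl exo) | CC(C)=CCC/C(C)=C/C[C@]12C[C@@H](CC=C(C)C)C(C)(C)[C@](C/C=C(\C)CCC=C(C)C)(C(=O)C(C(=O)c3ccc(O)c(O)c3)=C1O)C2=O | target

**Step count**

Total: 15 steps (13 on the main line, 2 for the allyl unit). Longest linear sequence: 13 steps (steps 1–3 and 6–15, from phloroglucinol).

**Steps most likely to fail**

1. Step 7 (Claisen). The first [3,3] shift may be followed by a Cope shift that carries the arm on from C1 to C5 or C3, or the ether may ionise and recombine through the primary allyl terminus; either process erases the C1–C8 connectivity.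
   Fallback (gives up the palladium closure; both ring-B bonds then come from conjugate addition): diol 9 is mono-acetylated (Ac2O, pyridine) to 2-(hydroxymethyl)-3-methylbut-2-en-1-yl acetate F1, which MnO2 oxidises to 2-formyl-3-methylbut-2-en-1-yl acetate F2. Arene 7 and F2 are combined under phase-transfer conditions (O-allyl-N-(9-anthracenylmethyl)cinchonidinium bromide or its cinchoninium pseudoenantiomer, CsOH·H2O, CH2Cl2, −50 °C). Dearomative conjugate addition at a geranylated carbon and loss of acetate give the α-methylene aldehyde F3, whose C5 enolate adds to the new enal in the same flask. DBU equilibration then leads to 18, where the route is rejoined; the enantiomeric purity of 18 would be raised by chiral-phase chromatography if needed.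

2. Step 9 (key step). The π-allyl intermediate may be captured at oxygen and rest as a cyclic allyl enol ether, or be diverted to C3, so that C5–C6 bond formation stalls.
   Fallback: from 13, methanolysis of the carbonate (K2CO3, MeOH, 0 °C) gives the allylic alcohol F4. MnO2 oxidises it to the α-methylene aldehyde F3, and DBU closes ring B by intramolecular conjugate addition of C5 and equilibrates C7, returning to the route at 18.

3. Step 10 (hydroboration). The acidic enol may consume the borane, and ring carbonyls or geranyl alkenes may be attacked before the hindered methylene beside C8Me2 reacts.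
   Fallback: from 14, radical anti-Markovnikov addition of benzenethiol (excess PhSH, AIBN (azobisisobutyronitrile), benzene, 75 °C) gives the phenyl sulfide F5. NaIO4 oxidises it to the sulfoxide F6, and a Pummerer rearrangement (trifluoroacetic anhydride, 2,6-lutidine; then aq. NaHCO3) unveils the C7 aldehyde as an epimer mixture, which enters the route at 17 and is equilibrated to 18 by DBU as in step 11.

**Further compounds**

F1 | step 7 | 2-(hydroxymethyl)-3-methylbut-2-en-1-yl acetate | CC(C)=C(CO)COC(C)=O
F2 | step 7 | 2-formyl-3-methylbut-2-en-1-yl acetate | CC(C)=C(C=O)COC(C)=O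
F3 | step 7 | (S)-dearomatised acylphloroglucinol with the C1 arm CMe2–C(=CH2)–CHO | O=C1C(C(=O)c2ccc(O[Si](C(C)C)(C(C)C)C(C)C)c(O[Si](C(C)C)(C(C)C)C(C)C)c2)=C(O)C(C/C=C(\C)CCC=C(C)C)=C(O)[C@]1(C/C=C(\C)CCC=C(C)C)C(C)(C)C(=C)C=O
F4 | step 9 | (S)-dearomatised acylphloroglucinol with the C1 arm CMe2–C(=CH2)–CH2OH | O=C1C(C(=O)c2ccc(O[Si](C(C)C)(C(C)C)C(C)C)c(O[Si](C(C)C)(C(C)C)C(C)C)c2)=C(O)C(C/C=C(\C)CCC=C(C)C)=C(O)[C@]1(C/C=C(\C)CCC=C(C)C)C(C)(C)C(=C)CO
F5 | step 10 | (1S,5S)-7-(phenylsulfanylmethyl) bicycle, C7 epimer mixture | CC(C)=CCC/C(C)=C/C[C@]12CC(CSc4ccccc4)C(C)(C)[C@](C/C=C(\C)CCC=C(C)C)(C(=O)C(C(=O)c3ccc(O[Si](C(C)C)(C(C)C)C(C)C)c(O[Si](C(C)C)(C(C)C)C(C)C)c3)=C1O)C2=O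
F6 | step 10 | (1S,5S)-7-(phenylsulfinylmethyl) bicycle, epimer mixture | CC(C)=CCC/C(C)=C/C[C@]12CC(CS(=O)c4ccccc4)C(C)(C)[C@](C/C=C(\C)CCC=C(C)C)(C(=O)C(C(=O)c3ccc(O[Si](C(C)C)(C(C)C)C(C)C)c(O[Si](C(C)C)(C(C)C)C(C)C)c3)=C1O)C2=O
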